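**Assumptions (one line each)**
- The SMILES corresponds to (2R) at the chroman quaternary carbon and (R) at the carbinol, both E alkenes. The chiral catalyst in Step 3 and the Ipc₂B-allyl enantiomer in Step 6 are taken to be the ones that deliver these configurations; I could not confirm the correct antipodes from memory.
- Ortho-farnesylation goes at C6 of the phenol, the only free position ortho to the OH.

**Retrosynthetic overview**
- Sargachromanol C ⇒ prenyl terminus made by cross-metathesis of a terminal allyl group ⇒ (R)-homoallylic alcohol from Brown allylation of an α-methyl enal.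
- The enal ⇐ allylic oxidation of the terminal E-methyl of a chromanyl farnesyl-type chain, which breaks the symmetry of the gem-dimethyl terminus.
- The only ring formed is the chroman, built early. The key step is an enantioface-selective Markovnikov hydroalkoxylation of the proximal trisubstituted alkene of an achiral ortho-farnesylphenol, which sets the quaternary (2R) centre.
- The farnesylphenol ⇐ mono-silylated methylhydroquinone (cheap aromatic feedstock) + farnesyl bromide.

---

**Step 1**
Reactants: 1 (2-methylbenzene-1,4-diol, methylhydroquinone); 2 (chlorotriisopropylsilane)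
Product: 3 (2-methyl-4-[(triisopropylsilyl)oxy]phenol)
Conditions: TIPSCl (1.0 equiv), imidazole, DMF, 0 °C→rt
Reagents that add atoms: TIPSCl, CC(C)[Si](Cl)(C(C)C)C(C)C
Why: Silylation of the hindered phenol is disfavoured, because the 1-OH is flanked by the methyl group, so the 4-OH is silylated selectively (chromatography removes minor regioisomer and bis-ether); this gives a base-, oxidant- and peroxide-stable phenol protecting group.

**Step 2**
Reactants: 3; 4 ((2E,6E)-farnesyl bromide)
Product: 5 (2-[(2E,6E)-farnesyl]-6-methyl-4-(TIPSO)phenol)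
Conditions: MeMgBr (1.0 equiv), Et₂O/toluene, 0 °C; then 4, 0→50 °C
Reagents that add atoms: farnesyl bromide, CC(C)=CCC/C(C)=C/CC/C(C)=C/CBr
Why: The magnesium phenoxide directs SN2 C-alkylation (ortho-selective Friedel–Crafts-type allylation) to the only free ortho position, the other ortho position being blocked by methyl and the para position by OTIPS; attack at the primary allylic carbon retains E geometry, and no stereocentre is formed.

**Step 3 (key step)**
Reactants: 5
Product: 6 ((2R)-2-[(3E)-4,8-dimethylnona-3,7-dien-1-yl]-2,8-dimethyl-6-(TIPSO)chromane)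
Conditions: chiral IDPi Brønsted acid (5 mol%, enantiomer giving 2R), cyclohexane, 10 °C, 48 h
Reagents that add atoms: none
Why: Proposed new method: a confined chiral imidodiphosphorimidate acid binds the phenol OH by hydrogen bonding and protonates the adjacent geranyl-type C2=C3 alkene at C2, so the phenol closes onto the tertiary C3 in a 6-membered Markovnikov cyclisation within the chiral ion pair. This differentiates the enantiotopic alkene faces of the achiral, mirror-symmetric substrate and sets the quaternary (2R) centre directly. The closest known chemistry is tocopherol-cyclase-type biomimetic chromanol formation and chiral-acid hydroalkoxylation of unactivated alkenes. The proximal alkene is favoured by tether proximity; the two distal trisubstituted alkenes should survive.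

**Step 4**
Reactants: 6
Product: 7 ((2R)-2-[(3E,7E)-9-hydroxy-4,8-dimethylnona-3,7-dien-1-yl]-2,8-dimethyl-6-(TIPSO)chromane)
Conditions: SeO₂ (10 mol%), TBHP (3 equiv, in decane), CH₂Cl₂, rt
Reagents that add atoms: TBHP, CC(C)(C)OO (oxygen source)
Why: Sharpless–Umbreit SeO₂/TBHP allylic oxidation (ene reaction then [2,3]-sigmatropic shift) hydroxylates the terminal E-methyl of the Me₂C=CH– group. This breaks the gem-dimethyl symmetry and gives the (E)-allylic alcohol, with any over-oxidised aldehyde converging in Step 5.

**Step 5**
Reactants: 7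
Product: 8 ((2E,6E)-2,6-dimethyl-9-[(2R)-2,8-dimethyl-6-(TIPSO)chroman-2-yl]nona-2,6-dienal)
Conditions: MnO₂ (20 equiv), CH₂Cl₂, rt
Reagents that add atoms: none
Why: Activated MnO₂ selectively oxidises the primary allylic alcohol to the α-methyl enal without touching the other alkenes or the quaternary centre.

**Step 6**
Reactants: 8; 9 ((+)-B-allyldiisopinocampheylborane, from (−)-α-pinene)
Product: 10 ((2R)-2-[(3E,7E,9R)-9-hydroxy-4,8-dimethyldodeca-3,7,11-trien-1-yl]-2,8-dimethyl-6-(TIPSO)chromane)
Conditions: 9 (1.1 equiv), Et₂O, −100→−78 °C; then NaOH, H₂O₂, THF/H₂O, 0 °C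
Reagents that add atoms: allyl-B(Ipc)₂, C=CCB(C1CC2CC(C1C)C2(C)C)C1CC2CC(C1C)C2(C)C (Ipc groups from (−)-α-pinene, 1S,2R,3S,5S; stereo omitted in SMILES)
Why: Brown asymmetric allylboration proceeds through a Zimmerman–Traxler chair in which the pinane ligands select the Re face of the enal, giving the (R)-carbinol; the basic peroxide workup is tolerated by the TIPS aryl ether.

**Step 7**
Reactants: 10; 11 (2-methylbut-2-ene)
Product: 12 (TIPS ether of sargachromanol C)
Conditions: Hoveyda–Grubbs II (5 mol%), 1,4-benzoquinone (10 mol%), 11 (20 equiv), CH₂Cl₂, 40 °C, sealed tube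
Reagents that add atoms: 2-methylbut-2-ene, CC=C(C)C
Why: Cross-metathesis of the unhindered monosubstituted allyl alkene with excess 2-methyl-2-butene converts CH=CH₂ into the prenyl CH=CMe₂; the hindered trisubstituted alkenes react far more slowly, and benzoquinone suppresses Ru–H isomerisation of the allylic alcohol, so no stereocentre is touched.

**Step 8**
Reactants: 12
Product: 13 (sargachromanol C)
Conditions: TBAF (1.5 equiv), AcOH (1.5 equiv), THF, 0 °C, 30 min, Ar
Reagents that add atoms: none
Why: Fluoride cleaves the aryl TIPS ether under buffered conditions, leaving the allylic alcohol, the three alkenes and both stereocentres intact.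

---

**Compound list**
1 | 2-methylbenzene-1,4-diol | Cc1cc(O)ccc1O | starting material
2 | chlorotriisopropylsilane | CC(C)[Si](Cl)(C(C)C)C(C)C | starting material
3 | 2-methyl-4-(TIPSO)phenol | Cc1cc(O[Si](C(C)C)(C(C)C)C(C)C)ccc1O | intermediate
4 | (2E,6E)-farnesyl bromide | CC(C)=CCC/C(C)=C/CC/C(C)=C/CBr | starting material
5 | 2-farnesyl-6-methyl-4-(TIPSO)phenol | CC(C)=CCC/C(C)=C/CC/C(C)=C/Cc1cc(O[Si](C(C)C)(C(C)C)C(C)C)cc(C)c1O | intermediate
6 | (2R)-chromane with 4,8-dimethylnona-3,7-dienyl chain | CC(C)=CCC/C(C)=C/CC[C@]1(C)CCc2cc(O[Si](C(C)C)(C(C)C)C(C)C)cc(C)c2O1 | intermediate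
7 | terminal (E)-allylic alcohol | OC/C(C)=C/CC/C(C)=C/CC[C@]1(C)CCc2cc(O[Si](C(C)C)(C(C)C)C(C)C)cc(C)c2O1 | intermediate
8 | α-methyl enal | O=C/C(C)=C/CC/C(C)=C/CC[C@]1(C)CCc2cc(O[Si](C(C)C)(C(C)C)C(C)C)cc(C)c2O1 | intermediate
9 | (+)-B-allyldiisopinocampheylborane | C=CCB(C1CC2CC(C1C)C2(C)C)C1CC2CC(C1C)C2(C)C (Ipc stereo as in name) | starting material (reagent)
10 | (9R)-homoallylic alcohol | C=CC[C@@H](O)/C(C)=C/CC/C(C)=C/CC[C@]1(C)CCc2cc(O[Si](C(C)C)(C(C)C)C(C)C)cc(C)c2O1 | intermediate
11 | 2-methylbut-2-ene | CC=C(C)C | starting material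
12 | TIPS-protected sargachromanol C | CC(C)=CC[C@@H](O)/C(C)=C/CC/C(C)=C/CC[C@]1(C)CCc2cc(O[Si](C(C)C)(C(C)C)C(C)C)cc(C)c2O1 | intermediate
13 | sargachromanol C | CC(C)=CC[C@@H](O)/C(C)=C/CC/C(C)=C/CC[C@]1(C)CCc2cc(O)cc(C)c2O1 | target

**Total steps:** 8. **Longest linear sequence:** 8 (from methylhydroquinone).

**Three steps most likely to fail**
1. **Step 3 (enantioselective hydroalkoxylation).** The acid might protonate the distal alkenes and cause polyene cyclisation, or give low ee. Fallback: cyclise 5 racemically with an achiral acid (BF₃·OEt₂ or CSA) and resolve chromane 6 by preparative chiral-phase SFC/HPLC, carrying (2R)-6 forward.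
2. **Step 4 (terminal E-methyl oxidation).** Two near-equivalent trisubstituted alkenes and Z-methyl oxidation give regioisomer mixtures. Fallback: selective NBS/H₂O bromohydrin at the terminal alkene, K₂CO₃ to the epoxide, H₅IO₆ cleavage to the aldehyde, then E-selective Wittig with Ph₃P=C(Me)CHO to give enal 8.
3. **Step 2 (ortho-C-farnesylation).** O-alkylation competes and yields are moderate. Fallback: ortho-brominate 3 (NBS, iPr₂NH) and couple the 6-bromophenol with farnesylzinc chloride under Pd (Negishi) catalysis.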